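## Retrosynthetic overview

1. Target 23 ⇐ ester 22 (fluoride cleavage of a 2-(trimethylsilyl)ethyl ester) ⇐ cyclopentadiene 13 + bromodiazoacetate 19: the carboxyl-bearing ring carbon is taken out, i.e. forward a one-carbon insertion of a bromo(alkoxycarbonyl)carbene that expands the five-membered ring to the six-membered one.
2. Enabling feature: the cyclopentadiene ring of 13 has two silyloxy groups in a 1,3-relation and a quaternary ring carbon (CH3, farnesyl). The C(OSi)=C(CH3) bond next to that quaternary carbon is the nucleophilic terminus of the dioxygenated diene, and the quaternary carbon blocks H-shift and aromatisation, so insertion between the O-bearing and the CH3-bearing carbon gives the dearomatised resorcylate directly.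
3. 13 ⇐ dione 11 ⇐ vinylogous ester 8 (γ-methylation, hydrolysis, double silylation); the quaternary stereocentre is disconnected at its C–CH2(farnesyl) bond: catalytic enantioselective alkylation of tin enolate 7 with farnesyl bromide 5.
4. 4 ⇐ 2-methylcyclopentane-1,3-dione 1 (enol ether, α'-methylation); carbene precursor 19 ⇐ 2-(trimethylsilyl)ethanol 14 + bromoacetyl bromide 15.
5. Ring order: the cyclopentane ring is bought with 1; a cyclopropane is fused to it transiently (20); the six-membered ring arises last, by opening of the shared bond.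

Key step: step 10

Remark: farnesyl = (2E,6E)-3,7,11-trimethyldodeca-2,6,10-trien-1-yl; dione 11 is drawn as the diketo tautomer although it should be largely enolised; stereocentres other than the quaternary carbon in 10, 11, 12 and 20 are left undefined because steps 6 and 10 remove them; step 3 is written for the catalyst antipode that gives (5R)-8.

## Route

Step 1
Reactants: 1 2-methylcyclopentane-1,3-dione
Product: 2 3-(2-methylpropoxy)-2-methylcyclopent-2-en-1-one
Conditions: i-BuOH, p-TsOH (cat.), toluene, reflux, Dean–Stark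
Reagents that add atoms: 2-methylpropan-1-ol, CC(C)CO
Why: Acid-catalysed enol etherification of a cyclic β-diketone with azeotropic removal of water gives the vinylogous ester needed for Stork–Danheiser enolate chemistry.

Step 2
Reactants: 2 3-(2-methylpropoxy)-2-methylcyclopent-2-en-1-one
Product: 4 (±)-3-(2-methylpropoxy)-2,5-dimethylcyclopent-2-en-1-one, via lithium 4-(2-methylpropoxy)-5-methylcyclopenta-1,4-dien-1-olate 3 (not isolated)
Conditions: LDA (commercial solution), THF, −78 °C; MeI, −78 → −20 °C
Reagents that add atoms: iodomethane, CI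
Why: Stork–Danheiser alkylation: kinetic deprotonation of a β-alkoxy enone occurs at the α'-carbon, and the cross-conjugated enolate is methylated there (the centre formed is racemic and becomes planar again in step 3).

Step 3
Reactants: 4 (±)-3-(2-methylpropoxy)-2,5-dimethylcyclopent-2-en-1-one; 5 (2E,6E)-farnesyl bromide
Product: 8 (5R)-5-farnesyl-3-(2-methylpropoxy)-2,5-dimethylcyclopent-2-en-1-one, via lithium 4-(2-methylpropoxy)-2,5-dimethylcyclopenta-1,4-dien-1-olate 6 (not isolated), via tributyltin enolate 7 (not isolated)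
Conditions: LDA, THF, −78 °C; Bu3SnCl, → 0 °C; solvent switch to benzene, filter; 5 (1.5 equiv), the appropriate enantiomer of (salen)Cr(III)Cl (10 mol %), Bu3SnOMe (10 mol %), 0 °C
Reagents that add atoms: none
Why: Cr(III)(salen)-catalysed enantioselective alkylation of tetrasubstituted tributyltin enolates of α-substituted cyclic ketones with allylic bromides (Jacobsen type) should form the quaternary stereocentre, the catalyst selecting the face of the achiral enolate 7, while SN2 attack at the primary carbon of 5 keeps the chain linear and E,E.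

Step 4
Reactants: 8 (5R)-5-farnesyl-3-(2-methylpropoxy)-2,5-dimethylcyclopent-2-en-1-one
Product: 10 (5R)-5-farnesyl-3-(2-methylpropoxy)-2,4,5-trimethylcyclopent-2-en-1-one (C-4 epimers), via lithium (5R)-5-farnesyl-3-(2-methylpropoxy)-2,5-dimethylcyclopenta-1,3-dien-1-olate 9 (not isolated)
Conditions: LDA, THF, −78 → −40 °C; MeI, −78 → 0 °C
Reagents that add atoms: iodomethane, CI
Why: With the α'-carbon quaternary, LDA can only remove the γ-proton, and the extended enolate of a β-alkoxy enone is alkylated at the γ-carbon (as with β-alkoxycrotonates and tetronates), which restores the vinylogous ester; the new CH(CH3) centre forms as an epimer mixture that is planarised in step 6.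

Step 5
Reactants: 10 (5R)-5-farnesyl-3-(2-methylpropoxy)-2,4,5-trimethylcyclopent-2-en-1-one
Product: 11 (4R)-4-farnesyl-2,4,5-trimethylcyclopentane-1,3-dione (epimers at C-2 and C-5, enol tautomers)
Conditions: 1 M aq. HCl, THF, 20 °C
Reagents that add atoms: water, O
Why: Acid hydrolysis of the vinylogous ester frees the β-diketone; dilute acid at room temperature should spare the trisubstituted alkenes, and the quaternary carbon has no enolisable hydrogen, so its configuration is kept.

Step 6
Reactants: 11 (4R)-4-farnesyl-2,4,5-trimethylcyclopentane-1,3-dione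
Product: 13 (5R)-5-farnesyl-2,4,5-trimethyl-1,3-bis(trimethylsilyloxy)cyclopenta-1,3-diene, via (5R)-5-farnesyl-2,4,5-trimethyl-3-(trimethylsilyloxy)cyclopent-2-en-1-one 12 (not isolated)
Conditions: TMSOTf (2.4 equiv), Et3N (3 equiv), CH2Cl2, 0 → 20 °C; pentane, filtration under argon; used crude
Reagents that add atoms: trimethylsilyl trifluoromethanesulfonate, C[Si](C)(C)OS(=O)(=O)C(F)(F)F
Why: Double soft enolisation of a β-diketone (the preparation of 1,3-bis(silyloxy)-1,3-dienes): O-silylation of the enol, then O-silylation of the vinylogous ester carbonyl and loss of the only remaining ring proton, at the CH(CH3) carbon; one constitution results because the other flank is quaternary.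

Step 7
Reactants: 14 2-(trimethylsilyl)ethanol; 15 bromoacetyl bromide
Product: 16 2-(trimethylsilyl)ethyl bromoacetate
Conditions: NaHCO3 (3 equiv), MeCN, 0 → 20 °C
Reagents that add atoms: none
Why: Acylation of a primary alcohol by an acyl bromide under mild bicarbonate buffering gives the ester whose alkyl group is later removed by fluoride.

Step 8
Reactants: 16 2-(trimethylsilyl)ethyl bromoacetate
Product: 18 2-(trimethylsilyl)ethyl diazoacetate, via 2-(trimethylsilyl)ethyl 2-[1,2-bis(4-methylbenzenesulfonyl)hydrazin-1-yl]acetate 17 (not isolated)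
Conditions: TsNHNHTs (2 equiv), DBU (5 equiv), THF, 0 °C
Reagents that add atoms: N,N'-bis(4-methylbenzenesulfonyl)hydrazine, Cc1ccc(cc1)S(=O)(=O)NNS(=O)(=O)c1ccc(C)cc1
Why: Fukuyama diazoacetate synthesis: N-alkylation of ditosylhydrazine by the bromoacetate, then base-induced loss of two sulfinate groups, gives the diazo ester without diazo transfer.

Step 9
Reactants: 18 2-(trimethylsilyl)ethyl diazoacetate
Product: 19 2-(trimethylsilyl)ethyl bromo(diazo)acetate
Conditions: NBS (1.1 equiv), DBU, CH2Cl2, 0 °C, 5 min; cold silica plug; used at once as a cold solution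
Reagents that add atoms: N-bromosuccinimide, O=C1CCC(=O)N1Br
Why: Electrophilic bromination of the diazo carbon of a diazoacetate with NBS and DBU, the known route to alkyl bromodiazoacetates, which are thermally labile and are therefore used cold and immediately.

Step 10
Reactants: 13 (5R)-5-farnesyl-2,4,5-trimethyl-1,3-bis(trimethylsilyloxy)cyclopenta-1,3-diene; 19 2-(trimethylsilyl)ethyl bromo(diazo)acetate
Product: 22 2-(trimethylsilyl)ethyl (3R)-3-farnesyl-6-hydroxy-2,3,5-trimethyl-4-oxocyclohexa-1,5-diene-1-carboxylate, via 2-(trimethylsilyl)ethyl (4R)-6-bromo-4-farnesyl-2,4,5-trimethyl-1,3-bis(trimethylsilyloxy)bicyclo[3.1.0]hex-2-ene-6-carboxylate 20 (not isolated), via 2-(trimethylsilyl)ethyl (3R)-3-farnesyl-2,3,5-trimethyl-4-oxo-6-(trimethylsilyloxy)cyclohexa-1,5-diene-1-carboxylate 21 (not isolated)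
Conditions: Rh2(esp)2 (1 mol %), Cs2CO3 (1.5 equiv), CH2Cl2, 19 (1.1 equiv, slow addition), −20 → 20 °C; aq. NaHCO3, then 5 % aq. citric acid/THF, 0 °C
Reagents that add atoms: none
Why: Proposed new method: the Rh(II) carbenoid from 19 should attack the terminal, methyl-bearing carbon of the 1,3-bis(silyloxy)diene of 13 and close the bromo(ester)cyclopropane 20 across the enol ether bond next to the quaternary carbon by an asynchronous [2+1] addition (3-exo closure of an oxocarbenium/rhodium-enolate zwitterion); loss of bromide with disrotatory 2π-electrocyclic opening of the ring-fusion bond (cyclopropyl-to-allyl cation, pushed by both silyloxy groups) then turns the five-membered ring into the six-membered ring, and transfer of one silyl group to bromide leaves dienone 21, whose silyl enol ether is hydrolysed on work-up (21 may be either O-silyl regioisomer; both give 22). The closest known reactions are the Rh2(esp)2-catalysed cyclopropanation–ring expansion of indoles with halodiazoacetates to quinoline-3-carboxylates (Ciamician–Dennstedt-type one-carbon insertion) and the dihalocarbene ring expansion of cyclic silyl enol ethers to 2-halo-enones. No new stereocentre survives: the cyclopropane centres are destroyed on opening, and the quaternary carbon is a spectator that never becomes planar, so its configuration is carried through. The step needs site selectivity between the two enol ether bonds and against the three farnesyl alkenes; attack at the diene terminus alone gives the doubly oxygen-stabilised vinylogous cation, and the silyloxydiene is far more nucleophilic than a trialkyl alkene, so slow addition of about one equivalent of 19 should suffice. The concerted opening needs the bromide endo (Woodward–Hoffmann–DePuy rule), which is the usual sense of halodiazoacetate cyclopropanation (ester exo), and an exo isomer could equilibrate through the reversible zwitterion. Cs2CO3 takes up the Me3SiBr/HBr set free so that the farnesyl chain is not protonated.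

Step 11
Reactants: 22 2-(trimethylsilyl)ethyl (3R)-3-farnesyl-6-hydroxy-2,3,5-trimethyl-4-oxocyclohexa-1,5-diene-1-carboxylate
Product: 23 (3R)-3-farnesyl-6-hydroxy-2,3,5-trimethyl-4-oxocyclohexa-1,5-diene-1-carboxylic acid (target, CID137333727)
Conditions: TBAF (2.5 equiv), THF, 0 → 20 °C; cold 0.1 M HCl to pH 3–4, extraction at 0 °C
Reagents that add atoms: none
Why: Fluoride-induced β-elimination of the 2-(trimethylsilyl)ethyl ester frees the acid without hydroxide or strong acid, so the vinylogous β-keto acid and the polyene should survive if kept cold to avoid decarboxylation.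

## Compound list

1 | 2-methylcyclopentane-1,3-dione | CC1C(=O)CCC1=O | starting material
2 | 3-(2-methylpropoxy)-2-methylcyclopent-2-en-1-one | CC1=C(OCC(C)C)CCC1=O | intermediate
3 | lithium 4-(2-methylpropoxy)-5-methylcyclopenta-1,4-dien-1-olate (not isolated) | [Li+].[O-]C1=CCC(OCC(C)C)=C1C | intermediate
4 | (±)-3-(2-methylpropoxy)-2,5-dimethylcyclopent-2-en-1-one | CC1CC(OCC(C)C)=C(C)C1=O | intermediate
5 | (2E,6E)-farnesyl bromide | CC(C)=CCC/C(C)=C/CC/C(C)=C/CBr | starting material
6 | lithium 4-(2-methylpropoxy)-2,5-dimethylcyclopenta-1,4-dien-1-olate (not isolated) | [Li+].[O-]C1=C(C)CC(OCC(C)C)=C1C | intermediate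
7 | tributyl{[4-(2-methylpropoxy)-2,5-dimethylcyclopenta-1,4-dien-1-yl]oxy}stannane, O-bound form (not isolated) | CCCC[Sn](CCCC)(CCCC)OC1=C(C)CC(OCC(C)C)=C1C | intermediate
8 | (5R)-5-farnesyl-3-(2-methylpropoxy)-2,5-dimethylcyclopent-2-en-1-one | CC(C)=CCC/C(C)=C/CC/C(C)=C/C[C@@]1(C)C(=O)C(C)=C(OCC(C)C)C1 | intermediate
9 | lithium (5R)-5-farnesyl-3-(2-methylpropoxy)-2,5-dimethylcyclopenta-1,3-dien-1-olate (not isolated) | [Li+].CC(C)=CCC/C(C)=C/CC/C(C)=C/C[C@@]1(C)C([O-])=C(C)C(OCC(C)C)=C1 | intermediate
10 | (5R)-5-farnesyl-3-(2-methylpropoxy)-2,4,5-trimethylcyclopent-2-en-1-one (C-4 epimers) | CC(C)=CCC/C(C)=C/CC/C(C)=C/C[C@@]1(C)C(=O)C(C)=C(OCC(C)C)C1C | intermediate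
11 | (4R)-4-farnesyl-2,4,5-trimethylcyclopentane-1,3-dione (diketo form shown) | CC(C)=CCC/C(C)=C/CC/C(C)=C/C[C@@]1(C)C(=O)C(C)C(=O)C1C | intermediate
12 | (5R)-5-farnesyl-2,4,5-trimethyl-3-(trimethylsilyloxy)cyclopent-2-en-1-one, one of two regioisomers (not isolated) | CC(C)=CCC/C(C)=C/CC/C(C)=C/C[C@@]1(C)C(=O)C(C)=C(O[Si](C)(C)C)C1C | intermediate
13 | (5R)-5-farnesyl-2,4,5-trimethyl-1,3-bis(trimethylsilyloxy)cyclopenta-1,3-diene | CC(C)=CCC/C(C)=C/CC/C(C)=C/C[C@@]1(C)C(O[Si](C)(C)C)=C(C)C(O[Si](C)(C)C)=C1C | intermediate
14 | 2-(trimethylsilyl)ethanol | C[Si](C)(C)CCO | starting material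
15 | bromoacetyl bromide | BrCC(Br)=O | starting material
16 | 2-(trimethylsilyl)ethyl bromoacetate | C[Si](C)(C)CCOC(=O)CBr | intermediate
17 | 2-(trimethylsilyl)ethyl 2-[1,2-bis(4-methylbenzenesulfonyl)hydrazin-1-yl]acetate (not isolated) | C[Si](C)(C)CCOC(=O)CN(NS(=O)(=O)c1ccc(C)cc1)S(=O)(=O)c1ccc(C)cc1 | intermediate
18 | 2-(trimethylsilyl)ethyl diazoacetate | C[Si](C)(C)CCOC(=O)C=[N+]=[N-] | intermediate
19 | 2-(trimethylsilyl)ethyl bromo(diazo)acetate | C[Si](C)(C)CCOC(=O)C(Br)=[N+]=[N-] | intermediate
20 | 2-(trimethylsilyl)ethyl (4R)-6-bromo-4-farnesyl-2,4,5-trimethyl-1,3-bis(trimethylsilyloxy)bicyclo[3.1.0]hex-2-ene-6-carboxylate (not isolated) | CC(C)=CCC/C(C)=C/CC/C(C)=C/C[C@@]1(C)C(O[Si](C)(C)C)=C(C)C2(O[Si](C)(C)C)C(Br)(C(=O)OCC[Si](C)(C)C)C12C | intermediate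
21 | 2-(trimethylsilyl)ethyl (3R)-3-farnesyl-2,3,5-trimethyl-4-oxo-6-(trimethylsilyloxy)cyclohexa-1,5-diene-1-carboxylate (not isolated) | CC(C)=CCC/C(C)=C/CC/C(C)=C/C[C@@]1(C)C(=O)C(C)=C(O[Si](C)(C)C)C(C(=O)OCC[Si](C)(C)C)=C1C | intermediate
22 | 2-(trimethylsilyl)ethyl (3R)-3-farnesyl-6-hydroxy-2,3,5-trimethyl-4-oxocyclohexa-1,5-diene-1-carboxylate | CC(C)=CCC/C(C)=C/CC/C(C)=C/C[C@@]1(C)C(=O)C(C)=C(O)C(C(=O)OCC[Si](C)(C)C)=C1C | intermediate
23 | (3R)-3-farnesyl-6-hydroxy-2,3,5-trimethyl-4-oxocyclohexa-1,5-diene-1-carboxylic acid | CC(C)=CCC/C(C)=C/CC/C(C)=C/C[C@@]1(C)C(=O)C(C)=C(O)C(C(=O)O)=C1C | target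

## Step count and risks

Total step count: 11. Longest linear sequence: 8 (steps 1–6, 10, 11); steps 7–9 form the three-step side branch to 19.

The three steps most likely to fail:

Step 10 (Proposed new method). The carbenoid may add to the internal enol ether bond or to a farnesyl alkene, the zwitterion may collapse to simple C-alkylation with silyl transfer instead of closing the cyclopropane, or a cyclopropane with exo bromide may not open. The fallback uses known chemistry and sets out from 13. Dibromocarbene (CHBr3, KOt-Bu, pentane, −30 °C) is added to the same terminal enol ether bond, as in the dihalocarbene ring expansion of silyl enol ethers, to give (4R)-6,6-dibromo-4-farnesyl-2,4,5-trimethyl-1,3-bis(trimethylsilyloxy)bicyclo[3.1.0]hex-2-ene F1. On warming and aqueous work-up this should open to (6R)-4-bromo-6-farnesyl-3-hydroxy-2,5,6-trimethylcyclohexa-2,4-dien-1-one F2. The enol is then masked as its sodium salt (NaH, THF, 0 °C), bromine–lithium exchange with t-BuLi at −78 °C gives the C-lithiated sodium enolate F3, and quenching with CO2 followed by cold dilute acid comes back to the route at the target 23, so step 11 is not needed.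

Step 3. Face selection by the catalyst may be poor, or turnover low, with the hindered trisubstituted allylic bromide, and O-alkylation may compete. The fallback sets out from 4: plain Stork–Danheiser alkylation (LDA, THF, −78 °C, then 5) through enolate 6 gives racemic 5-farnesyl-3-(2-methylpropoxy)-2,5-dimethylcyclopent-2-en-1-one F4. This is resolved by preparative chromatography on a chiral stationary phase (SFC); the (5S)-enantiomer F5 is set aside and the (5R)-enantiomer comes back to the route at 8.

Step 4. Methylation may go to the α-carbon or to oxygen of the extended enolate instead of the γ-carbon, or may run on to a second methylation. The fallback sets out from 8 and changes the order and the nucleophile. The enol ether is hydrolysed first (1 M HCl, THF) to (4R)-4-farnesyl-2,4-dimethylcyclopentane-1,3-dione F6. Its dilithium dienediolate F7 (LDA, 2.2 equiv, THF/DMPU, −78 → 0 °C) is then methylated with one equivalent of MeI at the only remaining α'-carbon, a β-diketone dianion alkylation, and the route is rejoined at 11.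

## Further compounds

F1 | step 10 | (4R)-6,6-dibromo-4-farnesyl-2,4,5-trimethyl-1,3-bis(trimethylsilyloxy)bicyclo[3.1.0]hex-2-ene | CC(C)=CCC/C(C)=C/CC/C(C)=C/C[C@@]1(C)C(O[Si](C)(C)C)=C(C)C2(O[Si](C)(C)C)C(Br)(Br)C12C
F2 | step 10 | (6R)-4-bromo-6-farnesyl-3-hydroxy-2,5,6-trimethylcyclohexa-2,4-dien-1-one | CC(C)=CCC/C(C)=C/CC/C(C)=C/C[C@@]1(C)C(=O)C(C)=C(O)C(Br)=C1C
F3 | step 10 | C-lithiated sodium enolate of F2 | [Na+].CC(C)=CCC/C(C)=C/CC/C(C)=C/C[C@@]1(C)C(=O)C(C)=C([O-])C([Li])=C1C
F4 | step 3 | (±)-5-farnesyl-3-(2-methylpropoxy)-2,5-dimethylcyclopent-2-en-1-one | CC(C)=CCC/C(C)=C/CC/C(C)=C/CC1(C)C(=O)C(C)=C(OCC(C)C)C1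
F5 | step 3 | (5S)-5-farnesyl-3-(2-methylpropoxy)-2,5-dimethylcyclopent-2-en-1-one | CC(C)=CCC/C(C)=C/CC/C(C)=C/C[C@]1(C)C(=O)C(C)=C(OCC(C)C)C1
F6 | step 4 | (4R)-4-farnesyl-2,4-dimethylcyclopentane-1,3-dione | CC(C)=CCC/C(C)=C/CC/C(C)=C/C[C@@]1(C)C(=O)C(C)C(=O)C1
F7 | step 4 | dilithium dienediolate of F6 | [Li+].[Li+].CC(C)=CCC/C(C)=C/CC/C(C)=C/C[C@@]1(C)C([O-])=C(C)C([O-])=C1
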